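Free catalyst in eta stands at 3.00 times its charge in epsilon, and the target at 6.0 min counts for 2.79 times as many substrate half-lives. The count is the logarithm to base two of the substrate charge over that charge minus target. Those two ratios give a reading of 0.935 for the order in free catalyst, which you take as first order.

| flask | substrate | coupling partner | free catalyst | time |
|---|---|---|---|---|
| epsilon | 150 mM | 450 mM | 3.00 mM |  |
| alpha | 90.0 mM | 390 mM | 3.00 mM |  |
| eta | 150 mM | 450 mM | 9.00 mM |  |
| delta | 150 mM | 900 mM | 0.990 mM | 30 min |

- epsilon run (time / min: [target] / mM): 6.0: 38.7; 12: 61.5; 18: 70.7; 24: 77.5; 30: 79.2
- alpha run (time / min: [target] / mM): 6.0: 19.3; 12: 33.4; 18: 41.2; 24: 45.4; 30: 47.8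
- eta run (time / min: [target] / mM): 6.0: 84.8; 12: 109.6; 18: 118.5; 24: 121.7; 30: 122.4

(scatter of a reading: 1 mM)

1. reaction order in [free catalyst] at the outset, round the charge of the epsilon run, defined at two percent of the substrate turned into target
2. target in the delta run at 30 min, as a share of the substrate charged

- Overall: substrate + coupling partner -> target, with free catalyst as catalyst.
- Constant volume, constant temperature.
- An order is taken over about fifteen percent of the charge, up and down.

Substrate is the limiting reagent, with coupling partner charged at 3.00 times as much in epsilon, but the target of the last epsilon reading stands for at least 17.6 % of that partner, so half-lives counted on substrate are a rough measure. Now climb the ladder of half-lives read over the first 6.0 min. Eta is quickest at 4.99 min, epsilon takes 13.9 min, and alpha 17.2 min. The bottom rung is the tail of epsilon, which gains 1.70 mM in its last interval, against a scatter of 1 mM. That is a rough half-life of 175 min, slower than any early rung. So by 30 min the epsilon curve is nearly flat.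

Epsilon ends at 0.361 mM⁻¹: these are the half-lives bought per millimolar of free catalyst. Alpha, with other charges of substrate and partner, reads 0.364 mM⁻¹, while eta reads less, 0.271 mM⁻¹. You carry the epsilon figure to delta, a long step in partner, and 0.990 mM of catalyst then buys 0.357 half-lives, or 21.9 % of the substrate as target.

The forecast gives order 1 and 43 %, above your figure, and adds: “The partner order is the main uncertainty”.

The flask gives order 1.0 and 25.7 % in delta, 3.8 percentage points above your figure, under these steps:

    free catalyst + substrate + coupling partner → target + free catalyst (45.18 M⁻² min⁻¹)
    target + coupling partner → side product (0.01890 M⁻¹ min⁻¹)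
    free catalyst + coupling partner → spent catalyst + coupling partner (0.09060 M⁻¹ min⁻¹)

Fitted with these true steps the runs leave a residual of 0.93 scatter units, against 9.0 for the main steps alone. Put back through the count, delta bought 0.433 mM⁻¹, against 0.361 mM⁻¹ for epsilon at 3.00 mM and 0.271 mM⁻¹ for eta at 9.00 mM.

The data were computed with constants of no real substance, noise included.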